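**Retrosynthetic overview**

1. The strategy rests on the O1–C2 bond of ring C. C2, the only stereocentre, is the β-carbon of (E)-2',4',3,4-tetrahydroxy-3',5-diprenylchalcone and O1 is its 2'-phenol oxygen, so ring C is closed last by chalcone isomerase (6-endo-trig oxa-Michael), which sets (2S) on the unprotected molecule.
2. The chalcone is cut at Cα=Cβ (Claisen–Schmidt) into a 3-prenylated 2,4-dihydroxyacetophenone (ring A) and a 5-prenylated 3,4-dihydroxybenzaldehyde (ring B), with the phenols masked as MOM ethers and unmasked before the enzyme step.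
3. The ring A prenyl group comes from an aromatic Claisen rearrangement of the 4-O-(1,1-dimethylallyl) ether (new C3–C bond); the ring B prenyl group comes from a Stille coupling at the C–Br bond of 3-bromo-4,5-dihydroxybenzaldehyde bis-MOM ether.
4. Ring order: rings A and B are purchased; ring C is the only ring made.

Key step: step 9

Remark: the C2 descriptor of the target SMILES reads (2S) (O1 > C1' > C3 > H), the configuration chalcone isomerase delivers; 3-chloro-3-methylbut-1-yne and tributyl(3-methylbut-2-en-1-yl)stannane are taken as purchased reagents.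

**Route**

Step 1
Reactants: 1 2,4-dihydroxyacetophenone; 2 3-chloro-3-methylbut-1-yne
Product: 3 1-[2-hydroxy-4-(2-methylbut-3-yn-2-yloxy)phenyl]ethanone
Conditions: K2CO3, KI (cat.), acetone, reflux
Reagents that add atoms: none
Why: Williamson etherification in which the 4-OH, the more acidic hydroxyl and the one not tied up in the hydrogen bond to the acetyl group, is alkylated by the tertiary propargylic chloride while the chelated 2-OH stays free.

Step 2
Reactants: 3 1-[2-hydroxy-4-(2-methylbut-3-yn-2-yloxy)phenyl]ethanone
Product: 4 1-[2-hydroxy-4-(2-methylbut-3-en-2-yloxy)phenyl]ethanone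
Conditions: H2 (1 atm), Pd on CaCO3 poisoned with Pb(OAc)2 (Lindlar catalyst), quinoline, EtOAc, rt, stopped after one equivalent of H2
Reagents that add atoms: none
Why: Lindlar semihydrogenation should stop at the terminal alkene on the poisoned catalyst and leave the aryl ketone untouched, giving the 1,1-dimethylallyl aryl ether.

Step 3
Reactants: 4 1-[2-hydroxy-4-(2-methylbut-3-en-2-yloxy)phenyl]ethanone
Product: 6 1-[2,4-dihydroxy-3-(3-methylbut-2-en-1-yl)phenyl]ethanone, via Claisen ortho-dienone 5 (not isolated)
Conditions: PhNEt2, 130 °C, N2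
Reagents that add atoms: none
Why: Aromatic Claisen rearrangement ([3,3]) transfers the allyl unit with inversion, so it arrives as a linear prenyl group at C3, the ortho position favoured by the bond fixation that the 2-OH···O=C chelate imposes on the ring, and the dienone then tautomerises to the phenol, leaving no stereocentre.

Step 4
Reactants: 6 1-[2,4-dihydroxy-3-(3-methylbut-2-en-1-yl)phenyl]ethanone
Product: 7 1-[2-hydroxy-4-(methoxymethoxy)-3-(3-methylbut-2-en-1-yl)phenyl]ethanone
Conditions: MOMCl (1.1 equiv), K2CO3, acetone, rt
Reagents that add atoms: chloromethyl methyl ether (MOMCl), COCCl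
Why: Williamson-type MOM ether formation should occur only at the 4-OH, because the 2-OH is hydrogen-bonded to the ketone and flanked by the prenyl group.

Step 5
Reactants: 8 3-bromo-4,5-dihydroxybenzaldehyde
Product: 9 3-bromo-4,5-bis(methoxymethoxy)benzaldehyde
Conditions: MOMCl (3 equiv), K2CO3, acetone, rt to reflux, N2
Reagents that add atoms: chloromethyl methyl ether (MOMCl), COCCl
Why: Exhaustive Williamson-type MOM ether formation on both catechol hydroxyls with excess reagent, the aldehyde and the aryl bromide being inert to these conditions.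

Step 6
Reactants: 9 3-bromo-4,5-bis(methoxymethoxy)benzaldehyde; 10 tributyl(3-methylbut-2-en-1-yl)stannane
Product: 11 3,4-bis(methoxymethoxy)-5-(3-methylbut-2-en-1-yl)benzaldehyde
Conditions: Pd(PPh3)4 (5 mol %), DMF, 100 °C, N2
Reagents that add atoms: none
Why: Stille cross-coupling, in which zerovalent palladium inserts into the C–Br bond, the prenyl group is transferred from tin, and reductive elimination at the less substituted allyl terminus should give the linear prenyl arene under neutral conditions that the aldehyde and the MOM ethers tolerate.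

Step 7
Reactants: 7 1-[2-hydroxy-4-(methoxymethoxy)-3-(3-methylbut-2-en-1-yl)phenyl]ethanone; 11 3,4-bis(methoxymethoxy)-5-(3-methylbut-2-en-1-yl)benzaldehyde
Product: 13 (E)-1-[2-hydroxy-4-(methoxymethoxy)-3-(3-methylbut-2-en-1-yl)phenyl]-3-[3,4-bis(methoxymethoxy)-5-(3-methylbut-2-en-1-yl)phenyl]prop-2-en-1-one, via aldol adduct 12 (not isolated)
Conditions: KOH (50% aq.), EtOH, 0 °C to rt, N2; cold aq. NH4Cl work-up
Reagents that add atoms: none
Why: Claisen–Schmidt condensation, in which the enolate of the methyl ketone adds to the non-enolisable aldehyde and the aldol loses water by E1cB to the thermodynamically favoured (E)-enone, with MOM ethers and prenyl groups stable to hydroxide.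

Step 8
Reactants: 13 the tris-MOM chalcone of step 7
Product: 14 (E)-1-[2,4-dihydroxy-3-(3-methylbut-2-en-1-yl)phenyl]-3-[3,4-dihydroxy-5-(3-methylbut-2-en-1-yl)phenyl]prop-2-en-1-one (2',4',3,4-tetrahydroxy-3',5-diprenylchalcone)
Conditions: HCl (ca. 1 M in MeOH), 25–40 °C, monitored; NaHCO3 quench; chromatography to remove any flavanone
Reagents that add atoms: none
Why: Acid-catalysed transacetalisation of the three aryl MOM ethers to methanol should free the phenols under the dilute, mild conditions customarily used to unmask prenylated chalcones, a 6'-deoxy-2'-hydroxychalcone closing to flavanone only slowly in acid.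

Step 9
Reactants: 14 (E)-2',4',3,4-tetrahydroxy-3',5-diprenylchalcone
Product: 16 (2S)-7,3',4'-trihydroxy-8,5'-diprenylflavanone, via enzyme-bound flavanone enol 15 (not isolated)
Conditions: chalcone isomerase (recombinant legume-type enzyme of Medicago sativa, EC 5.5.1.6), KH2PO4/K2HPO4 buffer pH 7.2 (degassed), DMSO (5% v/v), 25 °C, short incubation; prompt EtOAc extraction, neutral chromatography
Reagents that add atoms: none
Why: The enzyme should bind 14 with the 2'-oxygen ionised, polarise the carbonyl through its active-site hydrogen-bond network, let the 2'-phenoxide add to Cβ in an intramolecular oxa-Michael addition and protonate the resulting enolate 15 at C3. The closest known reaction is the chalcone isomerase cyclisation of 6'-deoxychalcones such as isoliquiritigenin and butein to (2S)-flavanones, which legume-type enzymes perform. Ring C closes in the 6-endo-trig mode, O1 bonding to C2 with the Cα=Cβ bond inside the new ring. The C2 stereocentre is under catalyst control: the protein shields one face of Cβ so that the oxygen reaches only the si face (C1' > Cα > H), which gives (2S). The step needs enantioface selectivity over the uncatalysed racemic closure and chemoselectivity for the 2'-oxygen; the first is secured because 14 lacks a 6'-hydroxyl and its 2'-hydroxyl is held in a hydrogen bond to the carbonyl, so the background closure is slow near neutral pH, and the second because only the 2'-oxygen can reach Cβ through a six-membered transition state. A short reaction and prompt extraction should limit reversible ring opening, and chalcone left by the equilibrium is recovered and resubmitted.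

**Compound list**

1 | 2,4-dihydroxyacetophenone | CC(=O)c1ccc(O)cc1O | starting material
2 | 3-chloro-3-methylbut-1-yne | CC(C)(Cl)C#C | starting material
3 | 1-[2-hydroxy-4-(2-methylbut-3-yn-2-yloxy)phenyl]ethanone | CC(=O)c1ccc(OC(C)(C)C#C)cc1O | intermediate
4 | 1-[2-hydroxy-4-(2-methylbut-3-en-2-yloxy)phenyl]ethanone | CC(=O)c1ccc(OC(C)(C)C=C)cc1O | intermediate
5 | Claisen ortho-dienone, 4-acetyl-3-hydroxy-2-(3-methylbut-2-en-1-yl)cyclohexa-3,5-dien-1-one (racemic at C2, not isolated) | CC(=O)C1=C(O)C(CC=C(C)C)C(=O)C=C1 | intermediate
6 | 1-[2,4-dihydroxy-3-(3-methylbut-2-en-1-yl)phenyl]ethanone | CC(=O)c1ccc(O)c(CC=C(C)C)c1O | intermediate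
7 | 1-[2-hydroxy-4-(methoxymethoxy)-3-(3-methylbut-2-en-1-yl)phenyl]ethanone | CC(=O)c1ccc(OCOC)c(CC=C(C)C)c1O | intermediate
8 | 3-bromo-4,5-dihydroxybenzaldehyde | O=Cc1cc(O)c(O)c(Br)c1 | starting material
9 | 3-bromo-4,5-bis(methoxymethoxy)benzaldehyde | O=Cc1cc(OCOC)c(OCOC)c(Br)c1 | intermediate
10 | tributyl(3-methylbut-2-en-1-yl)stannane | CCCC[Sn](CCCC)(CCCC)CC=C(C)C | starting material
11 | 3,4-bis(methoxymethoxy)-5-(3-methylbut-2-en-1-yl)benzaldehyde | O=Cc1cc(OCOC)c(OCOC)c(CC=C(C)C)c1 | intermediate
12 | aldol adduct, 3-hydroxy-1-[2-hydroxy-4-(methoxymethoxy)-3-prenylphenyl]-3-[3,4-bis(methoxymethoxy)-5-prenylphenyl]propan-1-one (racemic carbinol, not isolated) | COCOc1ccc(C(=O)CC(O)c2cc(OCOC)c(OCOC)c(CC=C(C)C)c2)c(O)c1CC=C(C)C | intermediate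
13 | (E)-1-[2-hydroxy-4-(methoxymethoxy)-3-(3-methylbut-2-en-1-yl)phenyl]-3-[3,4-bis(methoxymethoxy)-5-(3-methylbut-2-en-1-yl)phenyl]prop-2-en-1-one | COCOc1ccc(C(=O)/C=C/c2cc(OCOC)c(OCOC)c(CC=C(C)C)c2)c(O)c1CC=C(C)C | intermediate
14 | (E)-2',4',3,4-tetrahydroxy-3',5-diprenylchalcone | CC(C)=CCc1cc(/C=C/C(=O)c2ccc(O)c(CC=C(C)C)c2O)cc(O)c1O | intermediate
15 | enzyme-bound C3–C4 enol of the (2S)-flavanone (drawn neutral, not isolated) | CC(C)=CCc1cc([C@@H]2C=C(O)c3ccc(O)c(CC=C(C)C)c3O2)cc(O)c1O | intermediate
16 | (2S)-2-[3,4-dihydroxy-5-(3-methylbut-2-en-1-yl)phenyl]-7-hydroxy-8-(3-methylbut-2-en-1-yl)-2,3-dihydro-4H-chromen-4-one | CC(C)=CCc1cc([C@@H]2CC(=O)c3ccc(O)c(CC=C(C)C)c3O2)cc(O)c1O | target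

**Step count**

Total: 9 steps. Longest linear sequence: 7 steps (1, 2, 3, 4, 7, 8, 9) from 2,4-dihydroxyacetophenone; the ring B branch is 2 steps (5, 6).

**Steps most likely to fail**

1. Step 9. The enzyme may bind or turn over the substrate poorly, because the 3'-prenyl group sits beside the reacting 2'-oxygen and the 5-prenyl group enlarges ring B. The chalcone may also be poorly soluble in buffer, conversion stops at the chalcone/flavanone equilibrium, and a long incubation would let uncatalysed closure and ring opening erode the enantiomeric purity. Within the strategy, several chalcone isomerases (legume-type enzymes of Medicago sativa, Glycine max and Lotus japonicus, and the bacterial enzyme of Eubacterium ramulus) would be screened at analytical scale first. Fallback by known chemistry, setting out from 14: NaOAc in refluxing EtOH closes ring C without facial control to the racemic flavanone F1. Preparative HPLC on an amylose tris(3,5-dimethylphenylcarbamate) phase then separates 16 from the (2R)-flavanone F2. F2 is returned to the chalcone/flavanone equilibrium under the same NaOAc conditions and recycled. The fallback rejoins the route at 16.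

2. Step 8. Once the phenols are free, acid may add them across the neighbouring prenyl double bonds (2,2-dimethylchroman formation), methanol may add to the prenyl groups, and acid may close part of the chalcone to racemic flavanone. Fallback with a far more acid-labile protecting group, setting out from 6 and 8: 6 with 3,4-dihydro-2H-pyran and PPTS in CH2Cl2 should give the 4-O-tetrahydropyranyl ketone F3, and 8 under the same conditions the bis-tetrahydropyranyl bromoaldehyde F4. Stille coupling of F4 with 10 (Pd(PPh3)4, DMF) gives the prenylated bis-tetrahydropyranyl aldehyde F5. Claisen–Schmidt condensation of F3 with F5 (KOH, EtOH) gives the tris-tetrahydropyranyl chalcone F6. PPTS in MeOH at rt then removes the three acetals and the fallback rejoins the route at 14.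

3. Step 6. Allylic transposition during prenyl transfer could give the 1,1-dimethylallyl (reverse prenyl) isomer, and the C–Br bond could be reduced instead of coupled. Fallback that forms the C–C bond by SN2 alkylation, setting out from 9: HC(OMe)3 with catalytic PPTS in MeOH masks the aldehyde as the dimethyl acetal F7. Bromine–lithium exchange (n-BuLi, THF, −78 °C), transmetalation with CuBr·SMe2 and alkylation with prenyl bromide give the prenylated acetal F8. Brief treatment with dilute aqueous HCl in THF at 0 °C releases the aldehyde with the aryl MOM ethers intact, and the fallback rejoins the route at 11.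

**Further compounds**

F1 | step 9 | racemic 7,3',4'-trihydroxy-8,5'-diprenylflavanone | CC(C)=CCc1cc(C2CC(=O)c3ccc(O)c(CC=C(C)C)c3O2)cc(O)c1O
F2 | step 9 | (2R)-7,3',4'-trihydroxy-8,5'-diprenylflavanone | CC(C)=CCc1cc([C@H]2CC(=O)c3ccc(O)c(CC=C(C)C)c3O2)cc(O)c1O
F3 | step 8 | 1-[2-hydroxy-3-(3-methylbut-2-en-1-yl)-4-(tetrahydro-2H-pyran-2-yloxy)phenyl]ethanone | CC(=O)c1ccc(OC2CCCCO2)c(CC=C(C)C)c1O
F4 | step 8 | 3-bromo-4,5-bis(tetrahydro-2H-pyran-2-yloxy)benzaldehyde (diastereomer mixture) | O=Cc1cc(OC2CCCCO2)c(OC2CCCCO2)c(Br)c1
F5 | step 8 | 3-(3-methylbut-2-en-1-yl)-4,5-bis(tetrahydro-2H-pyran-2-yloxy)benzaldehyde (diastereomer mixture) | O=Cc1cc(OC2CCCCO2)c(OC2CCCCO2)c(CC=C(C)C)c1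
F6 | step 8 | (E)-2'-hydroxy-4',3,4-tris(tetrahydro-2H-pyran-2-yloxy)-3',5-diprenylchalcone (diastereomer mixture) | CC(C)=CCc1cc(/C=C/C(=O)c2ccc(OC3CCCCO3)c(CC=C(C)C)c2O)cc(OC2CCCCO2)c1OC1CCCCO1
F7 | step 6 | 1-bromo-5-(dimethoxymethyl)-2,3-bis(methoxymethoxy)benzene | COC(OC)c1cc(OCOC)c(OCOC)c(Br)c1
F8 | step 6 | 5-(dimethoxymethyl)-1,2-bis(methoxymethoxy)-3-(3-methylbut-2-en-1-yl)benzene | COC(OC)c1cc(OCOC)c(OCOC)c(CC=C(C)C)c1
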